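**Plan**

1. The target is achiral. Ring A carries the bridge CH2 at C1, 4-hydroxybenzyl groups at C2 and C6, OH at C3 and OMe at C5. A CH2–CH2 bridge links it to ring B, which carries 3-OH and 4-(4-hydroxybenzyl).
2. Retrosynthetic cuts, in order: the five O–benzyl bonds and one benzylic C–OH; the Cα'–ring B bond (aldehyde plus arylmagnesium); the C6–CH2Ar bond (Negishi coupling at a C6 bromide); C1–Cα and C2–C(aryl-bearing carbon) together (aryne insertion into an aroylacetate); in ring B the CH2–aryl bond (aldehyde plus ArMgBr).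
3. Enabling feature: on ring A the atoms C1 (bridge CH2), C2 (benzylic carbon) and C3 (oxygen) are contiguous. An alkyl/acyl pair beside an alkoxy group is what a 3-alkoxyaryne leaves when it inserts into the Cα–C(=O) bond of a β-ketoester.
4. Forward, no ring is formed and the chain is only joined: 3,5-dimethoxyphenol is taken to the silylaryl triflate; CsF and the ketoester fix C1 and C2; the C2 ketone steers demethylation to C3 and is then reduced; C6 is brominated and benzylated; the ester becomes the aldehyde; the ring B Grignard reagent adds; global hydrogenolysis finishes.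
5. Stereochemistry: none in the target. The carbinol centres made on the way are racemic and are removed by reduction.

Key step: step 5

Assumption: 4-(benzyloxy)phenylmagnesium bromide (THF solution) and 4-(benzyloxy)benzyl chloride are taken as purchased materials; ring A is numbered C1 (bridge carbon) to C6 as in line 1 of the plan.

**Route**

Step 1
Reactants: 1 3,5-dimethoxyphenol
Product: 2 3,5-dimethoxyphenyl N-isopropylcarbamate
Conditions: i-PrNCO, Et3N (cat.), CH2Cl2, 23 °C
Reagents that add atoms: isopropyl isocyanate, CC(C)N=C=O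
Why: Base-catalysed addition of the phenol to the isocyanate (carbamoylation) installs a directing group that can later be removed under mild basic conditions.

Step 2
Reactants: 2 3,5-dimethoxyphenyl N-isopropylcarbamate
Product: 6 3,5-dimethoxy-2-(trimethylsilyl)phenyl N-isopropylcarbamate, via N-silyl carbamate 3 (not isolated), via ortho-lithiated N-silyl carbamate 4 (not isolated), via N-silyl C-silyl carbamate 5 (not isolated)
Conditions: TBSOTf, TMEDA, Et2O, 0 to 23 °C; then n-BuLi, TMEDA, −78 °C; then TMSCl, −78 to 23 °C; aq. NaHSO4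
Reagents that add atoms: chlorotrimethylsilane, C[Si](C)(C)Cl
Why: Directed ortho-metalation, in which in situ N-silylation makes the secondary carbamate a strong directing group that cannot eliminate, lithiation occurs at the site flanked by the carbamate and a methoxy group (both such sites are equivalent by symmetry), TMSCl quenches the aryllithium and the N–Si bond is cleaved on acidic work-up.

Step 3
Reactants: 6 3,5-dimethoxy-2-(trimethylsilyl)phenyl N-isopropylcarbamate
Product: 8 3,5-dimethoxy-2-(trimethylsilyl)phenyl trifluoromethanesulfonate, via silylphenol 7 (not isolated)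
Conditions: DBU, Et2NH, MeCN, 40 °C; then PhNTf2, 23 °C
Reagents that add atoms: N-phenylbis(trifluoromethanesulfonimide), O=S(=O)(N(c1ccccc1)S(=O)(=O)C(F)(F)F)C(F)(F)F
Why: Base-induced E1cB loss of isopropyl isocyanate (trapped by Et2NH as a urea) frees the phenoxide, which is O-triflated in the same flask (carbamate cleavage and triflation), giving the ortho-silylaryl triflate without acidic conditions that could protodesilylate the electron-rich ring.

Step 4
Reactants: 9 4'-(benzyloxy)acetophenone
Product: 10 methyl 3-[4-(benzyloxy)phenyl]-3-oxopropanoate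
Conditions: NaH, (MeO)2CO, THF, reflux; aq. HCl
Reagents that add atoms: dimethyl carbonate, COC(=O)OC
Why: Claisen-type C-acylation of the ketone enolate by dimethyl carbonate, driven to completion by deprotonation of the β-ketoester formed.

Step 5
Reactants: 8 3,5-dimethoxy-2-(trimethylsilyl)phenyl trifluoromethanesulfonate; 10 methyl 3-[4-(benzyloxy)phenyl]-3-oxopropanoate
Product: 13 methyl 2-{2-[4-(benzyloxy)benzoyl]-3,5-dimethoxyphenyl}acetate, via 3,5-dimethoxybenzyne 11 (not isolated), via cesium benzocyclobutenoxide 12 (not isolated)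
Conditions: CsF (2.5 equiv), MeCN, 80 °C
Reagents that add atoms: none
Why: Fluoride attacks silicon of 8 and triflate leaves to give aryne 11; the cesium enolate of 10 adds through carbon to C1, the aryne carbon remote from the C3 methoxy group, and the resulting C2 aryl anion closes onto the ketone (4-exo-trig) to the benzocyclobutenoxide 12, which fragments by C–C cleavage to an ester-stabilised benzylic anion that is protonated to 13. This is the fluoride-induced aryne acyl-alkylation (insertion of an aryne into the Cα–C(=O) σ-bond of a β-ketoester), known for aroylacetates and for 3-alkoxy- and 3,5-dialkoxyarynes. No ring remains in the product and no stereocentre is formed; the two centres of 12 are lost on ring opening. The step needs regioselective addition to the unsymmetrical aryne, and the inductively withdrawing C3 methoxy group secures it by distorting the aryne so that the nucleophile attacks C1 and negative charge builds at C2 beside oxygen. It also needs closure onto the ketone and not the ester carbonyl, which the higher electrophilicity of the ketone provides; simple C-arylation without insertion is the competing path and should be limited by a slight excess of 8 at 80 °C.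

Step 6
Reactants: 13 methyl 2-{2-[4-(benzyloxy)benzoyl]-3,5-dimethoxyphenyl}acetate
Product: 14 methyl 2-{2-[4-(benzyloxy)benzoyl]-3-hydroxy-5-methoxyphenyl}acetate
Conditions: MgI2·OEt2, THF/toluene, 60 °C; aq. HCl
Reagents that add atoms: none
Why: Chelation-controlled ether cleavage, in which magnesium binds the ketone oxygen and the ortho C3 methoxy oxygen in a six-membered chelate and iodide removes that methyl group, while the C5 methoxy group, the remote benzyl ether and the methyl ester lack this activation.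

Step 7
Reactants: 14 methyl 2-{2-[4-(benzyloxy)benzoyl]-3-hydroxy-5-methoxyphenyl}acetate
Product: 15 methyl 2-{2-[4-(benzyloxy)benzyl]-3-hydroxy-5-methoxyphenyl}acetate
Conditions: Et3SiH, CF3CO2H, CH2Cl2, 0 to 23 °C
Reagents that add atoms: none
Why: Ionic hydrogenation, in which the protonated, donor-stabilised diaryl ketone takes hydride from Et3SiH twice (through the diarylmethyl cation) to give the diarylmethane, with the ester and the aryl benzyl ether expected to survive the short acid exposure.

Step 8
Reactants: 15 methyl 2-{2-[4-(benzyloxy)benzyl]-3-hydroxy-5-methoxyphenyl}acetate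
Product: 16 methyl 2-{2-[4-(benzyloxy)benzyl]-6-bromo-3-hydroxy-5-methoxyphenyl}acetate
Conditions: NBS (1.0 equiv), MeCN, −20 to 0 °C
Reagents that add atoms: N-bromosuccinimide, O=C1CCC(=O)N1Br
Why: Electrophilic aromatic bromination, for which only C4 and C6 of ring A are free, and C6 (para to the free phenol, ortho to the methoxy group) should be preferred over C4 (only ortho-activated, between two oxygens), the monoalkoxy aryl ring being far less reactive.

Step 9
Reactants: 16 methyl 2-{2-[4-(benzyloxy)benzyl]-6-bromo-3-hydroxy-5-methoxyphenyl}acetate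
Product: 17 methyl 2-{3-(benzyloxy)-2-[4-(benzyloxy)benzyl]-6-bromo-5-methoxyphenyl}acetate
Conditions: BnBr, K2CO3, DMF, 23 °C
Reagents that add atoms: benzyl bromide, BrCc1ccccc1
Why: Williamson etherification of the phenoxide, which K2CO3 forms without deprotonating the arylacetate, masks the phenol for the organometallic steps with a group that leaves in the final hydrogenolysis.

Step 10
Reactants: 17 methyl 2-{3-(benzyloxy)-2-[4-(benzyloxy)benzyl]-6-bromo-5-methoxyphenyl}acetate; 18 4-(benzyloxy)benzyl chloride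
Product: 20 methyl 2-{3-(benzyloxy)-2,6-bis[4-(benzyloxy)benzyl]-5-methoxyphenyl}acetate, via 4-(benzyloxy)benzylzinc chloride 19 (not isolated)
Conditions: 18, Zn dust, LiCl, THF, 23 °C; then 17, Pd(OAc)2 (2 mol %), SPhos (4 mol %), THF, 50 °C
Reagents that add atoms: none
Why: Negishi cross-coupling, in which zerovalent palladium formed from Pd(OAc)2 and SPhos inserts into the hindered C6–Br bond and the ester-tolerant benzylzinc chloride transfers the sp3 carbon, giving the C6 benzyl group directly at the methylene oxidation level.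

Step 11
Reactants: 20 methyl 2-{3-(benzyloxy)-2,6-bis[4-(benzyloxy)benzyl]-5-methoxyphenyl}acetate
Product: 21 2-{3-(benzyloxy)-2,6-bis[4-(benzyloxy)benzyl]-5-methoxyphenyl}acetaldehyde
Conditions: i-Bu2AlH (1.1 equiv), CH2Cl2, −78 °C; MeOH, then aq. potassium sodium tartrate (KNaC4H4O6)
Reagents that add atoms: none
Why: Partial reduction of the ester with diisobutylaluminium hydride, whose tetrahedral aluminium hemiacetal is stable at −78 °C and releases the aldehyde only on work-up; the aldehyde is used at once.

Step 12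
Reactants: 22 4-bromo-2-hydroxybenzaldehyde
Product: 23 2-(benzyloxy)-4-bromobenzaldehyde
Conditions: BnBr, K2CO3, DMF, 23 °C
Reagents that add atoms: benzyl bromide, BrCc1ccccc1
Why: Williamson etherification of the acidic ortho-formyl phenol protects the ring B oxygen as a hydrogenolysable ether.

Step 13
Reactants: 23 2-(benzyloxy)-4-bromobenzaldehyde; 24 4-(benzyloxy)phenylmagnesium bromide
Product: 25 [2-(benzyloxy)-4-bromophenyl][4-(benzyloxy)phenyl]methanol (racemic)
Conditions: THF, 0 °C; aq. NH4Cl
Reagents that add atoms: none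
Why: Grignard addition to the aldehyde, with the aryl bromide inert to the arylmagnesium reagent at 0 °C; the carbinol centre is formed racemic and is removed in step 14.

Step 14
Reactants: 25 [2-(benzyloxy)-4-bromophenyl][4-(benzyloxy)phenyl]methanol
Product: 26 2-(benzyloxy)-1-[4-(benzyloxy)benzyl]-4-bromobenzene
Conditions: Et3SiH, CF3CO2H, CH2Cl2, 0 °C
Reagents that add atoms: none
Why: Ionic hydrogenation of a benzhydrol, whose ionisation gives a cation stabilised by the ortho and para alkoxy groups that Et3SiH reduces, leaving the aryl bromide and benzyl ethers intact.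

Step 15
Reactants: 26 2-(benzyloxy)-1-[4-(benzyloxy)benzyl]-4-bromobenzene; 21 2-{3-(benzyloxy)-2,6-bis[4-(benzyloxy)benzyl]-5-methoxyphenyl}acetaldehyde
Product: 28 2-{3-(benzyloxy)-2,6-bis[4-(benzyloxy)benzyl]-5-methoxyphenyl}-1-{3-(benzyloxy)-4-[4-(benzyloxy)benzyl]phenyl}ethan-1-ol (racemic), via ring B arylmagnesium bromide 27 (not isolated)
Conditions: 26 (1.5 equiv), Mg turnings, THF, 50 °C; then 21, THF, −20 to 0 °C; aq. NH4Cl
Reagents that add atoms: none
Why: Grignard addition, in which magnesium inserts into the C–Br bond of 26 and the arylmagnesium bromide adds to the aldehyde carbon (the former ester carbon) to join ring B to the bridge; the carbinol centre is formed racemic and is erased in step 16.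

Step 16
Reactants: 28 2-{3-(benzyloxy)-2,6-bis[4-(benzyloxy)benzyl]-5-methoxyphenyl}-1-{3-(benzyloxy)-4-[4-(benzyloxy)benzyl]phenyl}ethan-1-ol
Product: 29 2,4-bis(4-hydroxybenzyl)-3-{2-[3-hydroxy-4-(4-hydroxybenzyl)phenyl]ethyl}-5-methoxyphenol (CNP0207338.0)
Conditions: H2 (1 atm), Pd/C (10 %), EtOAc/MeOH, HCl (cat.), 23 °C
Reagents that add atoms: none
Why: Catalytic hydrogenolysis over palladium cleaves the five O–benzyl bonds and, assisted by acid, the benzylic C–OH bond, while the aryl methyl ether and the diarylmethane C–C bonds are stable.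

**Compound list**

1 | 3,5-dimethoxyphenol | COc1cc(O)cc(OC)c1 | starting material
2 | 3,5-dimethoxyphenyl N-isopropylcarbamate | COc1cc(OC)cc(OC(=O)NC(C)C)c1 | intermediate
3 | 3,5-dimethoxyphenyl N-(tert-butyldimethylsilyl)-N-isopropylcarbamate (not isolated) | COc1cc(OC)cc(OC(=O)N(C(C)C)[Si](C)(C)C(C)(C)C)c1 | intermediate
4 | 2-lithio-3,5-dimethoxyphenyl N-(tert-butyldimethylsilyl)-N-isopropylcarbamate (not isolated) | COc1cc(OC)c([Li])c(OC(=O)N(C(C)C)[Si](C)(C)C(C)(C)C)c1 | intermediate
5 | 3,5-dimethoxy-2-(trimethylsilyl)phenyl N-(tert-butyldimethylsilyl)-N-isopropylcarbamate (not isolated) | COc1cc(OC)c([Si](C)(C)C)c(OC(=O)N(C(C)C)[Si](C)(C)C(C)(C)C)c1 | intermediate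
6 | 3,5-dimethoxy-2-(trimethylsilyl)phenyl N-isopropylcarbamate | COc1cc(OC)c([Si](C)(C)C)c(OC(=O)NC(C)C)c1 | intermediate
7 | 3,5-dimethoxy-2-(trimethylsilyl)phenol (not isolated) | COc1cc(O)c([Si](C)(C)C)c(OC)c1 | intermediate
8 | 3,5-dimethoxy-2-(trimethylsilyl)phenyl trifluoromethanesulfonate | COc1cc(OC)c([Si](C)(C)C)c(OS(=O)(=O)C(F)(F)F)c1 | intermediate
9 | 4'-(benzyloxy)acetophenone | CC(=O)c1ccc(OCc2ccccc2)cc1 | starting material
10 | methyl 3-[4-(benzyloxy)phenyl]-3-oxopropanoate | COC(=O)CC(=O)c1ccc(OCc2ccccc2)cc1 | intermediate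
11 | 3,5-dimethoxybenzyne (not isolated) | COC1=CC(OC)=CC#C1 | intermediate
12 | cesium alkoxide of methyl 8-[4-(benzyloxy)phenyl]-8-hydroxy-2,4-dimethoxybicyclo[4.2.0]octa-1,3,5-triene-7-carboxylate (not isolated; both centres undefined and transient) | COC(=O)C1c2cc(OC)cc(OC)c2C1([O-])c1ccc(OCc2ccccc2)cc1.[Cs+] | intermediate
13 | methyl 2-{2-[4-(benzyloxy)benzoyl]-3,5-dimethoxyphenyl}acetate | COC(=O)Cc1cc(OC)cc(OC)c1C(=O)c1ccc(OCc2ccccc2)cc1 | intermediate
14 | methyl 2-{2-[4-(benzyloxy)benzoyl]-3-hydroxy-5-methoxyphenyl}acetate | COC(=O)Cc1cc(OC)cc(O)c1C(=O)c1ccc(OCc2ccccc2)cc1 | intermediate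
15 | methyl 2-{2-[4-(benzyloxy)benzyl]-3-hydroxy-5-methoxyphenyl}acetate | COC(=O)Cc1cc(OC)cc(O)c1Cc1ccc(OCc2ccccc2)cc1 | intermediate
16 | methyl 2-{2-[4-(benzyloxy)benzyl]-6-bromo-3-hydroxy-5-methoxyphenyl}acetate | COC(=O)Cc1c(Br)c(OC)cc(O)c1Cc1ccc(OCc2ccccc2)cc1 | intermediate
17 | methyl 2-{3-(benzyloxy)-2-[4-(benzyloxy)benzyl]-6-bromo-5-methoxyphenyl}acetate | COC(=O)Cc1c(Br)c(OC)cc(OCc2ccccc2)c1Cc1ccc(OCc2ccccc2)cc1 | intermediate
18 | 4-(benzyloxy)benzyl chloride | ClCc1ccc(OCc2ccccc2)cc1 | starting material
19 | 4-(benzyloxy)benzylzinc chloride (not isolated) | Cl[Zn]Cc1ccc(OCc2ccccc2)cc1 | intermediate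
20 | methyl 2-{3-(benzyloxy)-2,6-bis[4-(benzyloxy)benzyl]-5-methoxyphenyl}acetate | COC(=O)Cc1c(Cc2ccc(OCc3ccccc3)cc2)c(OC)cc(OCc2ccccc2)c1Cc1ccc(OCc2ccccc2)cc1 | intermediate
21 | 2-{3-(benzyloxy)-2,6-bis[4-(benzyloxy)benzyl]-5-methoxyphenyl}acetaldehyde | O=CCc1c(Cc2ccc(OCc3ccccc3)cc2)c(OC)cc(OCc2ccccc2)c1Cc1ccc(OCc2ccccc2)cc1 | intermediate
22 | 4-bromo-2-hydroxybenzaldehyde | O=Cc1ccc(Br)cc1O | starting material
23 | 2-(benzyloxy)-4-bromobenzaldehyde | O=Cc1ccc(Br)cc1OCc1ccccc1 | intermediate
24 | 4-(benzyloxy)phenylmagnesium bromide | Br[Mg]c1ccc(OCc2ccccc2)cc1 | starting material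
25 | [2-(benzyloxy)-4-bromophenyl][4-(benzyloxy)phenyl]methanol (racemic) | OC(c1ccc(Br)cc1OCc1ccccc1)c1ccc(OCc2ccccc2)cc1 | intermediate
26 | 2-(benzyloxy)-1-[4-(benzyloxy)benzyl]-4-bromobenzene | Brc1ccc(Cc2ccc(OCc3ccccc3)cc2)c(OCc2ccccc2)c1 | intermediate
27 | {3-(benzyloxy)-4-[4-(benzyloxy)benzyl]phenyl}magnesium bromide (not isolated) | Br[Mg]c1ccc(Cc2ccc(OCc3ccccc3)cc2)c(OCc2ccccc2)c1 | intermediate
28 | 2-{3-(benzyloxy)-2,6-bis[4-(benzyloxy)benzyl]-5-methoxyphenyl}-1-{3-(benzyloxy)-4-[4-(benzyloxy)benzyl]phenyl}ethan-1-ol (racemic) | OC(Cc1c(Cc2ccc(OCc3ccccc3)cc2)c(OC)cc(OCc2ccccc2)c1Cc1ccc(OCc2ccccc2)cc1)c1ccc(Cc2ccc(OCc3ccccc3)cc2)c(OCc2ccccc2)c1 | intermediate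
29 | 2,4-bis(4-hydroxybenzyl)-3-{2-[3-hydroxy-4-(4-hydroxybenzyl)phenyl]ethyl}-5-methoxyphenol | COc1cc(O)c(Cc2ccc(O)cc2)c(CCc2ccc(Cc3ccc(O)cc3)c(O)c2)c1Cc1ccc(O)cc1 | target

**Step count and risks**

Total steps: 16. Longest linear sequence: 12 steps (steps 1, 2, 3, 5, 6, 7, 8, 9, 10, 11, 15, 16).

Steps most likely to fail:

Step 15. The basic arylmagnesium reagent may deprotonate the readily enolised, hindered arylacetaldehyde instead of adding to it, and the aldehyde may self-condense or oxidise while being handled after step 11. The fallback sets out from ester 20 and avoids any enolisable carbonyl. LiAlH4 in THF should reduce 20 to 2-{3-(benzyloxy)-2,6-bis[4-(benzyloxy)benzyl]-5-methoxyphenyl}ethan-1-ol F1. PPh3, I2 and imidazole should convert it into 1-(benzyloxy)-2,4-bis[4-(benzyloxy)benzyl]-3-(2-iodoethyl)-5-methoxybenzene F2. Nickel-catalysed reductive cross-electrophile coupling of this primary iodide with aryl bromide 26 (NiI2, 4,4'-di-tert-butyl-2,2'-bipyridine, Zn dust, DMA) should give 1-(benzyloxy)-2,4-bis[4-(benzyloxy)benzyl]-3-(2-{3-(benzyloxy)-4-[4-(benzyloxy)benzyl]phenyl}ethyl)-5-methoxybenzene F3. Hydrogenolysis under the conditions of step 16 then comes back to the route at 29.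

Step 10. Oxidative addition at the electron-rich bromide, which is flanked by two ortho substituents, may be slow, so that protodebromination and homocoupling of the benzylzinc reagent take over. The fallback sets out from phenol 15 and forms the C6–CH2 bond by electrophilic substitution instead of cross-coupling. Acid-catalysed Friedel–Crafts benzylation with 4-(benzyloxy)benzyl alcohol (Sc(OTf)3 cat., MeNO2 or hexafluoroisopropanol), directed para to the free phenol, should give methyl 2-{2,6-bis[4-(benzyloxy)benzyl]-3-hydroxy-5-methoxyphenyl}acetate F4. Benzylation with BnBr and K2CO3 as in step 9 comes back to the route at 20.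

Step 7. The diarylmethyl cation may be captured by the neighbouring ester (lactonisation to an isochromanone and onward reduction to the free acid), and the aryl benzyl ether may be lost in the acid. The fallback sets out from 14 and reduces under basic conditions through an ortho-quinone methide. ClCO2Et and Et3N should give methyl 2-{2-[4-(benzyloxy)benzoyl]-3-[(ethoxycarbonyl)oxy]-5-methoxyphenyl}acetate F5. NaBH4 in THF/H2O reduces the ketone, the carbonate migrates to the new alkoxide and is expelled, and the ortho-quinone methide takes up a second hydride, coming back to the route at 15.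

**Further compounds**

F1 | step 15 | 2-{3-(benzyloxy)-2,6-bis[4-(benzyloxy)benzyl]-5-methoxyphenyl}ethan-1-ol | OCCc1c(Cc2ccc(OCc3ccccc3)cc2)c(OC)cc(OCc2ccccc2)c1Cc1ccc(OCc2ccccc2)cc1
F2 | step 15 | 1-(benzyloxy)-2,4-bis[4-(benzyloxy)benzyl]-3-(2-iodoethyl)-5-methoxybenzene | ICCc1c(Cc2ccc(OCc3ccccc3)cc2)c(OC)cc(OCc2ccccc2)c1Cc1ccc(OCc2ccccc2)cc1
F3 | step 15 | 1-(benzyloxy)-2,4-bis[4-(benzyloxy)benzyl]-3-(2-{3-(benzyloxy)-4-[4-(benzyloxy)benzyl]phenyl}ethyl)-5-methoxybenzene | COc1cc(OCc2ccccc2)c(Cc2ccc(OCc3ccccc3)cc2)c(CCc2ccc(Cc3ccc(OCc4ccccc4)cc3)c(OCc3ccccc3)c2)c1Cc1ccc(OCc2ccccc2)cc1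
F4 | step 10 | methyl 2-{2,6-bis[4-(benzyloxy)benzyl]-3-hydroxy-5-methoxyphenyl}acetate | COC(=O)Cc1c(Cc2ccc(OCc3ccccc3)cc2)c(OC)cc(O)c1Cc1ccc(OCc2ccccc2)cc1
F5 | step 7 | methyl 2-{2-[4-(benzyloxy)benzoyl]-3-[(ethoxycarbonyl)oxy]-5-methoxyphenyl}acetate | CCOC(=O)Oc1cc(OC)cc(CC(=O)OC)c1C(=O)c1ccc(OCc2ccccc2)cc1
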